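(The runs were computed for an exercise, noise included.)

I read maple and alder at 50 h, twice the last reading of the dawn run, so I need a count that can walk past the readings.

| flask | left-handed substrate | right-handed substrate | partner | precatalyst | added ligand | impurity | remark | time |
|---|---|---|---|---|---|---|---|---|
| autumn | 20 mM | 20 mM | 34 mM | 24 µM | 0.14 mM | 5.7 µM | run made earlier |  |
| noon | 20 mM | 20 mM | 56 mM | 24 µM | 0.14 mM | 5.7 µM | run made earlier |  |
| dawn | 20 mM | 20 mM | 65 mM | 24 µM | 0.14 mM | 5.7 µM | run made earlier |  |
| maple | 20 mM | 20 mM | 40.0 mM | 24 µM | 0.14 mM | 5.7 µM |  | 50 h |
| alder | 20 mM | 20 mM | 80.0 mM | 24 µM | 0.14 mM | 5.7 µM |  | 50 h |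

- autumn (time / h: right-handed substrate / %, left-handed substrate / %): 5.00: 48.7, 48.8; 10.0: 49.1, 45.3; 15.0: 46.3, 42.1; 20.0: 44.6, 38.2; 25.0: 43.0, 33.8
- noon (time / h: right-handed substrate / %, left-handed substrate / %): 2.00: 49.8, 49.3; 4.00: 49.6, 48.2; 8.00: 48.5, 44.9; 12.0: 46.2, 40.9; 25.0: 38.8, 26.1
- dawn (time / h: right-handed substrate / %, left-handed substrate / %): 2.00: 50.0, 50.2; 4.00: 48.9, 49.0; 8.00: 46.4, 45.1; 12.0: 45.1, 38.6; 25.0: 36.4, 23.0

(scatter of a reading: 0.5 percentage points)

* which one finishes higher in excess of right-handed substrate over left-handed substrate among what is left of the two ("neither" within 2 percentage points) (maple / alder / neither)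
* excess of right-handed substrate over left-handed substrate among what is left of the two at the end, maple
* excess of right-handed substrate over left-handed substrate among what is left of the two at the end, alder

- free catalyst is single-handed; left-handed substrate and right-handed substrate are mirror images of each other, charged as a racemate, each of them at the stated concentration
- what was read earlier has a scatter of 0.5 percentage points, one standard deviation
- an excess is below zero if the other one leads

At the bench I count halvings of the left-handed substrate, which falls faster than the right-handed one. The last dawn reading gives s = 2.45 for the selectivity factor s, the logarithm of the fraction of left-handed substrate left divided by that of the right-handed substrate left; it is a reading, with its scatter. So while n halvings pass for the left-handed substrate, n/s pass for the right-handed one, and the excess follows from those two counts.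

The rest is finding n. By 25.0 h the dawn run has counted 1.12 halvings and the autumn run 0.565, a ratio of 1.98 against 1.91 in partner charged, so I scale n with partner. The dawn count stood at 0.373 at 12.0 h, so it rises with time to the power 1.50, a slow start. Scaled so, maple reaches 1.95 halvings and alder 3.89, with excesses of 38.0% and 66.3%.

Here the rule stops, since it holds partner at its charge. Partner over the two substrates together is 1.00 in maple and 2.00 in alder, and at one partner per substrate those counts use 58.2% of maple's partner and 40.0% of alder's. So I run each count on the charge less half of what is used: 1.38 halvings for maple and 3.11 for alder. My excesses are then 27.5% and 56.3%.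

The forecast names alder, with 30% for maple and 58% for alder, each a little above mine; it too rests on the observation that “Selectivity is steady across the runs”.

The flask gives 31.1% for maple and 60.8% for alder, so alder finishes higher.

free catalyst + impurity → spent catalyst (k = 1.91 × 10⁵ M⁻¹ h⁻¹); partner + free catalyst + right-handed substrate → free catalyst + right-handed product (k = 8.33 × 10⁵ M⁻² h⁻¹); free catalyst + added ligand ⇌ idle complex, settled at all times (K = 1.80 × 10⁵ M⁻¹); partner + free catalyst + left-handed substrate → free catalyst + left-handed product (k = 2.01 × 10⁶ M⁻² h⁻¹); precatalyst → free catalyst (k = 0.0384 h⁻¹) Maple keeps 33% of its left-handed substrate and 63% of its right-handed one, and s carries the first figure to 63.6%. The neighbour flask, maple with 0.0097 mM of impurity, keeps 40% of its left-handed substrate at 50.0 h. There s gives 68.8% of the right-handed one and an excess of 26.5%, and that flask stands at 26.1%.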